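The easy step comes first: the initiator falls by a plain first-order step with a half-life of 49.5 s.

| flask | substrate | coupling partner | initiator | radical scavenger | time | remark |
|---|---|---|---|---|---|---|
| delta | 20 mM | 18.0 mM (fed, over 64.0 s) | 2.0 mM | 0.40 mM | 80 s | a stirred flask in which coupling partner is dosed at a steady rate over 64.0 s without added volume, worked up at 80 s |
| theta | 20 mM | 18.0 mM | 2.0 mM | 0.40 mM | 80 s | everything together in a closed stirred flask, run for 80 s |
| gamma | 20 mM | 18.0 mM | 2.0 mM | 0.40 mM |  | one stirred flow tank at steady state, fed with the mixture as stated, mean residence time 80 s |
| zeta | 20 mM (fed, over 64.0 s) | 18.0 mM | 2.0 mM | 0.40 mM | 80 s | all but substrate at the start; substrate goes in evenly over 64.0 s, the run ends at 80 s |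

    initiator → 2 initiating radical (k1 = 0.0140 s⁻¹)
    substrate + initiating radical → capped initiator + first chain carrier (k2 = 1.35 × 10⁶ L mol⁻¹ s⁻¹)
    substrate + second chain carrier → by-product + first chain carrier (k3 = 39000 L mol⁻¹ s⁻¹)
    2 second chain carrier → ended chains B (k4 = 1.2 × 10⁶ L mol⁻¹ s⁻¹)
    second chain carrier + radical scavenger → ended chains C (k5 = 2.98 × 10⁷ L mol⁻¹ s⁻¹)
    2 first chain carrier → ended chains A (k6 = 5 × 10⁶ L mol⁻¹ s⁻¹)
    coupling partner + first chain carrier → product + second chain carrier (k7 = 52100 L mol⁻¹ s⁻¹)

- order of the set-ups by the amount of product at the outlet or at the end, in percent of the substrate put in, highest first (delta / theta / gamma / zeta)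
- amount of product at the outlet or at the end, in percent of the substrate put in, delta
- amount of product at the outlet or at the end, in percent of the substrate put in, theta
- amount of product at the outlet or at the end, in percent of the substrate put in, gamma
- amount of product at the outlet or at the end, in percent of the substrate put in, zeta

- a species is counted by the substrate in it: one ended chains A counts as two
- for a step with 2 of a species take k times the square, and two of it per event
- the stated concentrations are those of everything mixed, before any reaction; amounts are the same in each set-up
- the feed brings no volume worth counting
- run time (delta): 80 s

Theta, everything mixed in a closed flask, looks contradictory: the first chain carrier ends with a constant 96.0 times larger than that of the step making product, yet I expect product to far outrun the radicals started.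

I freeze the two carriers at a quasi-steady state, where their making balances their loss, and let that level drift with the initiator further on. Each carrier is handed over as fast as the other, so at the charge the second chain carrier stands at 1.20 times the first, and ending balances starting at 0.0560 mM s⁻¹. That puts the first chain carrier at 0.00204 mM, far below the coupling partner. Ending goes with the square of this small level and product with its first power, so the chain length is 34.1 turns per radical started. The level gives 9.41 s as the clearance time, one over the product constant times the frozen level of first chain carrier.

The level follows the square root of the initiator, so over 80 s it acts for 61.3 s of full-level time. I strike 7.14 s for the scavenger, taking radicals as they start. The remaining 54.1 s is 5.75 clearance times, leaving 0.0574 mM of coupling partner. That partner is the limiting reagent, with a cap of 90.0%, so I commit to 89.7% for theta and reckon no other flask here.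

The forecast reads theta > zeta > delta > gamma, with 83.5% for delta, 89.3% for theta, 76% for gamma and 85.5% for zeta, on the ground that “a long chain runs at a rate set by the square root of initiation”.

The flask gives theta > zeta > delta > gamma: 89.8% in theta, 87.0% in zeta, 83.6% in delta and 76.0% in gamma; theta left until 800 s reaches 89.8%. In the tank gamma the initiator stands at 0.943 mM, and after the scavenger's feed 0.0214 mM s⁻¹ of radicals remains. Keeping the ratio of the carriers as I reckoned it at the charge, the clearance time in gamma is 15.2 s. The charge over one plus residence time by clearance time gives 2.88 mM of coupling partner in gamma, and the reading stands at 2.80 mM.

(All constants belong to no real substance; the result is computed.)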